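**Retrosynthetic overview**
1. Target 12 is opened at the benzylic C2–O1 bond. This C–O bond, and with it the only ring (the oxolane), is made in the last step by a silicon-tethered radical relay on the bis(iodomethylsilyl) ether 10 of the C2-symmetric diol 8.
2. 10 comes from diol 8 (silylation, halide exchange); 8 comes from bis-imide 7 (hydride cleavage of both auxiliaries).
3. 7 comes from two molecules of imide 4 by oxidative enolate homocoupling, which makes the central C–C bond and both carbon stereocentres (R,R).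
4. 4 comes from acid 1 and oxazolidinone 2.

Assumption: the target is read from the SMILES as the (2S,3R,4R) isomer (aryl trans to CH2OH, CH2OH cis to benzyl); 1, 2 and (bromomethyl)chlorodimethylsilane are taken as catalogue chemicals.

**Step 1**
Reactants: 1 3-(3,4,5-trimethoxyphenyl)propanoic acid; 2 (S)-4-isopropyloxazolidin-2-one
Product: 4 (S)-4-isopropyl-3-[3-(3,4,5-trimethoxyphenyl)propanoyl]oxazolidin-2-one, via mixed pivalic anhydride 3 (not isolated)
Conditions: PivCl, Et3N, THF, −20 °C; then 2, LiCl, −20 °C → rt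
Reagents that add atoms: none
Why: Mixed-anhydride N-acylation of an oxazolidinone (pivaloyl activation, LiCl-assisted); the oxazolidinone attacks the unhindered acyl carbon of 3, and no stereocentre is formed.

**Step 2**
Reactants: 4 (S)-4-isopropyl-3-[3-(3,4,5-trimethoxyphenyl)propanoyl]oxazolidin-2-one (two molecules)
Product: 7 (4S,4'S)-3,3'-[(2R,3R)-2,3-bis(3,4,5-trimethoxybenzyl)butanedioyl]bis(4-isopropyloxazolidin-2-one), via lithium Z-enolate 5 (not isolated), via trichlorotitanium Z-enolate 6 (not isolated)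
Conditions: LiN(iPr)2, THF, −78 °C; then TiCl4 (CH2Cl2 solution), −78 °C → rt
Reagents that add atoms: none
Why: Oxidative enolate homocoupling: the enolate is transmetallated to tetravalent titanium and two chelated enolates join carbon to carbon with reduction to trivalent titanium; each α-carbon reacts on the face away from the isopropyl group of its own auxiliary, so both new centres are R (a reported outcome for 3-arylpropanoyl oxazolidinones).

**Step 3**
Reactants: 7 (4S,4'S)-3,3'-[(2R,3R)-2,3-bis(3,4,5-trimethoxybenzyl)butanedioyl]bis(4-isopropyloxazolidin-2-one)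
Product: 8 (2R,3R)-2,3-bis(3,4,5-trimethoxybenzyl)butane-1,4-diol
Conditions: LiBH4, MeOH (2.2 equiv), THF, 0 °C → rt
Reagents that add atoms: none
Why: Reductive cleavage of N-acyl oxazolidinones by LiBH4 (hydride attacks the lithium-chelated exocyclic carbonyl); any lactone formed on the way is reduced on to the diol, and the α-centres are not enolised, so R,R is kept.

**Step 4**
Reactants: 8 (2R,3R)-2,3-bis(3,4,5-trimethoxybenzyl)butane-1,4-diol
Product: 10 (2R,3R)-1,4-bis{[(iodomethyl)dimethylsilyl]oxy}-2,3-bis(3,4,5-trimethoxybenzyl)butane, via bis(bromomethylsilyl) ether 9 (not isolated)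
Conditions: BrCH2SiMe2Cl (2.3 equiv), Et3N, DMAP (cat.), CH2Cl2, 0 °C; filter, concentrate; then NaI, acetone, rt, dark
Reagents that add atoms: (bromomethyl)chlorodimethylsilane, C[Si](C)(Cl)CBr; sodium iodide, [Na+].[I-]
Why: Nishiyama–Stork-type O-silylation of both primary alcohols, then Finkelstein exchange (SN2 at the α-silyl carbon) installs the C–I radical precursor; the stereocentres are not involved.

**Step 5**
Reactants: 10 (2R,3R)-1,4-bis{[(iodomethyl)dimethylsilyl]oxy}-2,3-bis(3,4,5-trimethoxybenzyl)butane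
Product: 12 [(2S,3R,4R)-2-(3,4,5-trimethoxyphenyl)-4-(3,4,5-trimethoxybenzyl)oxolan-3-yl]methanol, via trimethylsilyl ether 11 (not isolated)
Conditions: fac-Ir(ppy)3 [tris(2-phenylpyridinato)iridium] (1 mol %), propylene oxide (5 equiv), MeCN (0.05 M, degassed), 450 nm LEDs, rt, stopped when 10 is consumed; then K2CO3 (cat.), MeOH, rt
Reagents that add atoms: none
Why: Proposed new method: the photoexcited iridium complex reduces one C–I bond, the α-silyl primary radical takes a benzylic hydrogen from the γ-carbon through a seven-membered 1,6-hydrogen-atom-transfer transition state (its tether ends as a trimethylsilyl group), the electron-rich benzylic radical is oxidised by the tetravalent iridium complex (or captured by iodine) to the benzylic cation, and the δ silyl-ether oxygen of the other arm closes the oxolane with loss of its own silyl group as the iodosilane, which propylene oxide destroys so that ring closure cannot reverse; the process is redox-neutral and the first ring closure expels the only other oxidising tether, so 11 carries no C–I bond and a second closure to the furofuran is blocked, while C2 is set S because the aryl group takes the position trans to the neighbouring CH2OSi group in the envelope transition state on the planar cation (2,3-trans, also the more stable arrangement); this is a radical-polar crossover etherification whose closest known reaction types are silicon-tethered 1,6-hydrogen-atom transfer used for remote desaturation of alcohols under photoexcited palladium catalysis and photoredox radical-polar crossover of alkyl iodides, neither of which has been used to make a C–O bond or an oxolane from a 1,4-diol.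

**Compound list**
1 | 3-(3,4,5-trimethoxyphenyl)propanoic acid | COc1cc(CCC(O)=O)cc(OC)c1OC | starting material
2 | (S)-4-isopropyloxazolidin-2-one | CC(C)[C@H]1COC(=O)N1 | starting material
3 | 2,2-dimethylpropanoic 3-(3,4,5-trimethoxyphenyl)propanoic anhydride | COc1cc(CCC(=O)OC(=O)C(C)(C)C)cc(OC)c1OC | intermediate
4 | (S)-4-isopropyl-3-[3-(3,4,5-trimethoxyphenyl)propanoyl]oxazolidin-2-one | COc1cc(CCC(=O)N2[C@@H](C(C)C)COC2=O)cc(OC)c1OC | intermediate
5 | lithium (Z)-enolate of 4 | [Li+].[O-]/C(=C\Cc1cc(OC)c(OC)c(OC)c1)N1[C@@H](C(C)C)COC1=O | intermediate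
6 | trichlorotitanium (Z)-enolate of 4 | Cl[Ti](Cl)(Cl)O/C(=C\Cc1cc(OC)c(OC)c(OC)c1)N1[C@@H](C(C)C)COC1=O | intermediate
7 | (4S,4'S)-3,3'-[(2R,3R)-2,3-bis(3,4,5-trimethoxybenzyl)butanedioyl]bis(4-isopropyloxazolidin-2-one) | COc1cc(C[C@@H](C(=O)N2[C@@H](C(C)C)COC2=O)[C@@H](Cc2cc(OC)c(OC)c(OC)c2)C(=O)N2[C@@H](C(C)C)COC2=O)cc(OC)c1OC | intermediate
8 | (2R,3R)-2,3-bis(3,4,5-trimethoxybenzyl)butane-1,4-diol | COc1cc(C[C@@H](CO)[C@H](CO)Cc2cc(OC)c(OC)c(OC)c2)cc(OC)c1OC | intermediate
9 | (2R,3R)-1,4-bis{[(bromomethyl)dimethylsilyl]oxy}-2,3-bis(3,4,5-trimethoxybenzyl)butane | COc1cc(C[C@@H](CO[Si](C)(C)CBr)[C@H](CO[Si](C)(C)CBr)Cc2cc(OC)c(OC)c(OC)c2)cc(OC)c1OC | intermediate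
10 | (2R,3R)-1,4-bis{[(iodomethyl)dimethylsilyl]oxy}-2,3-bis(3,4,5-trimethoxybenzyl)butane | COc1cc(C[C@@H](CO[Si](C)(C)CI)[C@H](CO[Si](C)(C)CI)Cc2cc(OC)c(OC)c(OC)c2)cc(OC)c1OC | intermediate
11 | trimethyl{[(2S,3R,4R)-2-(3,4,5-trimethoxyphenyl)-4-(3,4,5-trimethoxybenzyl)oxolan-3-yl]methoxy}silane | COc1cc(C[C@H]2CO[C@H](c3cc(OC)c(OC)c(OC)c3)[C@H]2CO[Si](C)(C)C)cc(OC)c1OC | intermediate
12 | [(2S,3R,4R)-2-(3,4,5-trimethoxyphenyl)-4-(3,4,5-trimethoxybenzyl)oxolan-3-yl]methanol | COc1cc(C[C@H]2CO[C@H](c3cc(OC)c(OC)c(OC)c3)[C@H]2CO)cc(OC)c1OC | target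

**Totals**
Total step count: 5. Longest linear sequence: 5 (1 → 4 → 7 → 8 → 10 → 12).

**Three steps most likely to fail**

Step 5 (the proposed new step). Likely failures are slow electron transfer to the α-silyl iodide, Friedel–Crafts closure of the benzylic cation onto the second arene (aryltetralin) instead of capture by the silyl-ether oxygen, and some 1,7-hydrogen transfer. The fallback uses only known lignan chemistry; it sets out from 4 and comes back at 12.
- The sodium enolate of 4 (NaN(SiMe3)2, THF, −78 °C) is alkylated with tert-butyl bromoacetate on the face away from the isopropyl group to give tert-butyl (3R)-4-[(4S)-4-isopropyl-2-oxooxazolidin-3-yl]-4-oxo-3-(3,4,5-trimethoxybenzyl)butanoate F1.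
- LiBH4 (THF, 0 °C) removes the auxiliary, and TsOH (cat., toluene, 50 °C) lactonises the hydroxy ester to (4R)-4-(3,4,5-trimethoxybenzyl)dihydrofuran-2(3H)-one F2.
- Its lithium enolate (LiN(SiMe3)2, THF, −78 °C) adds to 3,4,5-trimethoxybenzaldehyde trans to the benzyl group, giving (3S,4R)-3-[hydroxy(3,4,5-trimethoxyphenyl)methyl]-4-(3,4,5-trimethoxybenzyl)dihydrofuran-2(3H)-one F3 (both carbinol epimers).
- LiAlH4 (THF, 0 °C) gives (2R,3R)-2-[hydroxy(3,4,5-trimethoxyphenyl)methyl]-3-(3,4,5-trimethoxybenzyl)butane-1,4-diol F4.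
- Camphorsulfonic acid (cat., CH2Cl2, 0 °C → rt) closes the oxolane by SN1 cycloetherification through the benzylic cation; both carbinol epimers converge on the 2,3-trans product 12.

Step 2. Likely failures are a moderate yield, incomplete R,R selectivity, or Lewis-acid damage to the trimethoxyarenes. The fallback drops the auxiliary and secures the configuration by separation and resolution; it sets out from 1 and comes back at 8.
- The dianion of 1 (LiN(iPr)2, 2.2 equiv, THF, 0 °C) is coupled with I2 (0.5 equiv, −78 °C → rt) to 2,3-bis(3,4,5-trimethoxybenzyl)butanedioic acid F5 (racemic pair plus meso).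
- The racemic diastereomer is freed from the meso acid by crystallisation and resolved as its salt with 1-phenylethylamine of the required handedness to give (2R,3R)-2,3-bis(3,4,5-trimethoxybenzyl)butanedioic acid F6.
- LiAlH4 (THF, reflux) reduces F6 to 8.

Step 3. Likely failures are ring-opening of the oxazolidinones or a stalled reduction on the hindered vicinal bis-imide. The fallback removes the auxiliaries by acyl transfer before reduction; it sets out from 7 and comes back at 8.
- LiOCH2Ph (THF, 0 °C) converts 7 into dibenzyl (2R,3R)-2,3-bis(3,4,5-trimethoxybenzyl)butanedioate F7.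
- LiAlH4 (THF, 0 °C) reduces F7 to 8.

**Further compounds**
F1 | step 5 | tert-butyl (3R)-4-[(4S)-4-isopropyl-2-oxooxazolidin-3-yl]-4-oxo-3-(3,4,5-trimethoxybenzyl)butanoate | COc1cc(C[C@H](CC(=O)OC(C)(C)C)C(=O)N2[C@@H](C(C)C)COC2=O)cc(OC)c1OC
F2 | step 5 | (4R)-4-(3,4,5-trimethoxybenzyl)dihydrofuran-2(3H)-one | COc1cc(C[C@H]2COC(=O)C2)cc(OC)c1OC
F3 | step 5 | (3S,4R)-3-[hydroxy(3,4,5-trimethoxyphenyl)methyl]-4-(3,4,5-trimethoxybenzyl)dihydrofuran-2(3H)-one (carbinol epimers) | COc1cc(C[C@H]2COC(=O)[C@@H]2C(O)c2cc(OC)c(OC)c(OC)c2)cc(OC)c1OC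
F4 | step 5 | (2R,3R)-2-[hydroxy(3,4,5-trimethoxyphenyl)methyl]-3-(3,4,5-trimethoxybenzyl)butane-1,4-diol (carbinol epimers) | COc1cc(C[C@@H](CO)[C@H](CO)C(O)c2cc(OC)c(OC)c(OC)c2)cc(OC)c1OC
F5 | step 2 | 2,3-bis(3,4,5-trimethoxybenzyl)butanedioic acid (racemic pair plus meso) | COc1cc(CC(C(O)=O)C(Cc2cc(OC)c(OC)c(OC)c2)C(O)=O)cc(OC)c1OC
F6 | step 2 | (2R,3R)-2,3-bis(3,4,5-trimethoxybenzyl)butanedioic acid | COc1cc(C[C@@H](C(O)=O)[C@@H](Cc2cc(OC)c(OC)c(OC)c2)C(O)=O)cc(OC)c1OC
F7 | step 3 | dibenzyl (2R,3R)-2,3-bis(3,4,5-trimethoxybenzyl)butanedioate | COc1cc(C[C@@H](C(=O)OCc2ccccc2)[C@@H](Cc2cc(OC)c(OC)c(OC)c2)C(=O)OCc2ccccc2)cc(OC)c1OC
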